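**Assumptions.** Eudesmane numbering is used (C3 ester carbon, C4 tertiary carbinol, C5/C10 ring fusion, C8 ketone, C11 carbinol of the side chain). The target SMILES is read as (3S,4S,5R,10R), i.e. 3β-angeloyloxy-4α,11-dihydroxy-5αH-eudesm-6-en-8-one with a (Z)-2-methylbut-2-enoate (angelate); the 3-O and 4-OH are trans. The sense of induction of the chiral acid in step 1 cannot be predicted, so the antipode that gives (5R,10R)-2 must be found by experiment.

**Retrosynthetic overview**
1. Target 7 ⇒ 5: the 11-hydroxy-6-en-8-one unit comes from the 7(11)-en-8-one by a singlet-oxygen ene reaction and reduction (no ring formed).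
2. 5 ⇒ 3 + 4: the 3β-angelate comes from the 3α,4α-diol (cuauhtemone) by esterification with inversion; 3 ⇒ 2 by α-face dihydroxylation of the 3,4-alkene.
3. 2 ⇒ 1: the C5–C10 bond is made by proton-initiated transannular cyclization of achiral germacrone, rendered enantioselective by a chiral acid.
4. Ring order: the ten-membered germacrane ring is supplied by 1; one transannular closure then creates rings A and B together.

**Route**

Step 1
Reactants: 1 germacrone
Product: 2 (5R,10R)-eudesma-3,7(11)-dien-8-one
Conditions: IDPi acid (imidodiphosphorimidate from two 3,3'-bis[3,5-bis(trifluoromethyl)phenyl]-BINOL units, each of the handedness that gives 2, N-triflyl on both phosphorus atoms; 5 mol%), CHCl3/(CF3)3COH 4:1, 4 Å MS, −40 °C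
Reagents that add atoms: none
Why: Proposed new method: germacrone has no stereocentre and its planar-chiral ring conformers interconvert quickly, so a confined chiral acid can protonate C1 of one conformer selectively (dynamic kinetic asymmetric protonation), the C10 cation is captured by C5 of the E-4,5-alkene through the crossed chair–chair conformer to give the trans-decalin with 10β-methyl and 5α-H (5R,10R), and the counter-anion removes the axial 3α-H of the C4 cation to give the 3,4-alkene; the closest known reactions are the racemic protic-acid transannular cyclization of germacrone to eudesmadienones and chiral-acid-catalysed asymmetric protonation-initiated cation–olefin (polyene) cyclizations.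

Step 2
Reactants: 2 (5R,10R)-eudesma-3,7(11)-dien-8-one
Product: 3 cuauhtemone (3α,4α-dihydroxyeudesm-7(11)-en-8-one)
Conditions: OsO4 (2 mol%), NMO (1.5 equiv), acetone/H2O 4:1, 0 °C → rt
Reagents that add atoms: N-methylmorpholine N-oxide, C[N+]1([O-])CCOCC1; water, O; both oxygens are delivered through osmium tetroxide, O=[Os](=O)(=O)=O
Why: Upjohn cis-dihydroxylation attacks only the electron-rich trisubstituted 3,4-alkene (the tetrasubstituted enone alkene is electron-poor and hindered) and from the α-face, anti to the axial C10 methyl that is syn-axial to C4, which sets 3R and 4S (3α-OH axial, 4α-OH equatorial, 4β-CH3).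

Step 3
Reactants: 3 cuauhtemone; 4 angelic acid
Product: 5 (3S,4S,5R,10R)-3β-angeloyloxy-4α-hydroxyeudesm-7(11)-en-8-one
Conditions: angelic acid (2 equiv), PPh3 (2 equiv), DIAD (2 equiv), toluene, 0 °C → 40 °C
Reagents that add atoms: angelic acid (4), C/C=C(/C)C(=O)O
Why: Mitsunobu esterification activates only the secondary 3α-OH (the tertiary 4-OH is inert and, being cis, cannot close to an epoxide) and the carboxylate displaces it by SN2 with inversion to give the equatorial 3β-ester (3S); because the acid acts as nucleophile and is never acyl-activated, the (Z)-geometry of the angelate is kept.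

Step 4
Reactants: 5 (3S,4S,5R,10R)-3β-angeloyloxy-4α-hydroxyeudesm-7(11)-en-8-one
Product: 7 (3S,4S,5R,10R)-3β-angeloyloxy-4α,11-dihydroxyeudesm-6-en-8-one (target), via 11-hydroperoxide 6 (not isolated)
Conditions: O2, meso-tetraphenylporphyrin (1 mol%), visible-light LED, CH2Cl2, −20 °C; then PPh3 (1.2 equiv), −20 °C → rt
Reagents that add atoms: dioxygen, O=O
Why: Schenck ene reaction of singlet oxygen with the s-cis (pulegone-type) enone follows the gem effect, so oxygen bonds to the β-carbon C11 and hydrogen is taken from C6 (the alkyl group geminal to the carbonyl), moving the double bond to C6=C7; PPh3 reduces the hydroperoxide to the alcohol, no new stereocentre arises (C11 carries two methyls), and the conjugated angelate is far less reactive towards singlet oxygen and is not isomerized by the low-energy sensitizer.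

**Compound list**
1 | germacrone, (3E,7E)-3,7-dimethyl-10-(propan-2-ylidene)cyclodeca-3,7-dien-1-one | C/C1=C\CC/C(C)=C/CC(=C(C)C)C(=O)C1 | starting material
2 | (5R,10R)-eudesma-3,7(11)-dien-8-one (trans-decalin, 10β-CH3, 5α-H) | CC1=CCC[C@]2(C)CC(=O)C(=C(C)C)C[C@@H]12 | intermediate
3 | cuauhtemone, (3R,4S,5R,10R)-3α,4α-dihydroxyeudesm-7(11)-en-8-one | O[C@@H]1CC[C@]2(C)CC(=O)C(=C(C)C)C[C@H]2[C@]1(C)O | intermediate
4 | angelic acid, (Z)-2-methylbut-2-enoic acid | C/C=C(/C)C(=O)O | starting material
5 | (3S,4S,5R,10R)-3β-angeloyloxy-4α-hydroxyeudesm-7(11)-en-8-one | C/C=C(/C)C(=O)O[C@H]1CC[C@]2(C)CC(=O)C(=C(C)C)C[C@H]2[C@]1(C)O | intermediate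
6 | (3S,4S,5R,10R)-3β-angeloyloxy-11-hydroperoxy-4α-hydroxyeudesm-6-en-8-one (in equilibrium with its cyclic hemiperketal) | C/C=C(/C)C(=O)O[C@H]1CC[C@]2(C)CC(=O)C(C(C)(C)OO)=C[C@H]2[C@]1(C)O | intermediate (not isolated)
7 | (3S,4S,5R,10R)-3β-angeloyloxy-4α,11-dihydroxyeudesm-6-en-8-one | C/C=C(/C)C(=O)O[C@H]1CC[C@]2(C)CC(=O)C(C(C)(C)O)=C[C@H]2[C@]1(C)O | target

**Totals.** Total step count: 4. Longest linear sequence: 4 steps (1 → 2 → 3 → 5 → 7; angelic acid 4 enters in step 3).

**Steps most likely to fail, with fallbacks**

Step 1 (highest risk). The chiral-acid cyclization is unprecedented on this substrate. It may give low enantioselectivity, the 4(15)- or 4(5)-alkene isomers, or the 4-ol if water is present. The fallback sets out from 1 and gives up catalytic enantiocontrol in favour of resolution. The known racemic protic-acid transannular cyclization (TsOH·H2O 10 mol%, CH2Cl2, rt) gives 2 as a racemate, that is, together with (5S,10S)-eudesma-3,7(11)-dien-8-one F1. Preparative chiral supercritical-fluid chromatography on an amylose tris(3,5-dimethylphenylcarbamate) phase separates the two antipodes. The fallback comes back to the route at 2.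

Step 3. The SN2 displacement at C3 is next to a fully substituted carbon carrying an axial methyl. Elimination of the axial oxyphosphonium, or a cyclic phosphorane of the cis-diol, may win. The fallback sets out from 3 and replaces inversion by oxidation and reduction.
- Parikh–Doering oxidation (SO3·pyridine, DMSO, iPr2NEt, 0 °C) of the secondary alcohol gives (4S,5R,10R)-4-hydroxyeudesm-7(11)-ene-3,8-dione F2.
- NaBH4 in MeOH/CH2Cl2 at −78 °C reduces the saturated α-hydroxy ketone faster than the hindered cross-conjugated enone. Axial hydride attack from the α-face, anti to the axial 4β-methyl, gives the equatorial alcohol (3S,4S,5R,10R)-3β,4α-dihydroxyeudesm-7(11)-en-8-one F3.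
- Angelic acid 4 is activated with 2,4,6-trichlorobenzoyl chloride and Et3N in toluene as angelic 2,4,6-trichlorobenzoic anhydride F4. This acylates the secondary 3β-OH of F3 at 80 °C without Z/E isomerization and leaves the tertiary 4-OH free.
- The fallback comes back to the route at 5.

Step 4. Hydrogen abstraction from the C11 methyls (giving the 7-hydroperoxy-11-ene isomer), slow reaction of the enone, or over-oxidation could erode the yield. The fallback sets out from 5 and replaces the ene reaction by an ionic addition–elimination.
- Hydroxyselenation of the enone double bond (N-(phenylseleno)phthalimide, H2O, camphorsulfonic acid 10 mol%, CH2Cl2, rt) puts selenium on the α-carbon C7 and hydroxyl on the tertiary β-carbon C11. The angelate alkene would have to form a secondary cation and is left alone. The product is (3S,4S,5R,7S,10R)-3β-angeloyloxy-4α,11-dihydroxy-7-(phenylselanyl)eudesman-8-one F5; the C7 configuration is immaterial.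
- H2O2 (30%) and pyridine in CH2Cl2 at 0 °C oxidize it to the selenoxide of F5, (3S,4S,5R,7S,10R)-3β-angeloyloxy-4α,11-dihydroxy-7-(phenylseleninyl)eudesman-8-one F6. This undergoes syn-elimination on warming to rt; only C6 carries β-hydrogens, so the 6,7-alkene is the sole outcome.
- The fallback comes back to the route at 7.

**Further compounds**
F1 | step 1 | (5S,10S)-eudesma-3,7(11)-dien-8-one (enantiomer of 2) | CC1=CCC[C@@]2(C)CC(=O)C(=C(C)C)C[C@H]12
F2 | step 3 | (4S,5R,10R)-4-hydroxyeudesm-7(11)-ene-3,8-dione | O=C1CC[C@]2(C)CC(=O)C(=C(C)C)C[C@H]2[C@]1(C)O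
F3 | step 3 | (3S,4S,5R,10R)-3β,4α-dihydroxyeudesm-7(11)-en-8-one | O[C@H]1CC[C@]2(C)CC(=O)C(=C(C)C)C[C@H]2[C@]1(C)O
F4 | step 3 | angelic 2,4,6-trichlorobenzoic anhydride | C/C=C(/C)C(=O)OC(=O)c1c(Cl)cc(Cl)cc1Cl
F5 | step 4 | (3S,4S,5R,7S,10R)-3β-angeloyloxy-4α,11-dihydroxy-7-(phenylselanyl)eudesman-8-one | C/C=C(/C)C(=O)O[C@H]1CC[C@]2(C)CC(=O)[C@@]([Se]c3ccccc3)(C(C)(C)O)C[C@H]2[C@]1(C)O
F6 | step 4 | (3S,4S,5R,7S,10R)-3β-angeloyloxy-4α,11-dihydroxy-7-(phenylseleninyl)eudesman-8-one (mixture at selenium) | C/C=C(/C)C(=O)O[C@H]1CC[C@]2(C)CC(=O)[C@@]([Se](=O)c3ccccc3)(C(C)(C)O)C[C@H]2[C@]1(C)O
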